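**Plan**
- Retrosynthesis: cut the C5–vinyl bond (Heck) and O1–C2 (benzylic C–O closure); then take ring A apart at C4–C5, C5–C6, C7–C7a and C3a–C7a into an α-diazo enone and ethoxyethyne; then cut the enone C=C (Wittig) and C2–C3 (aldol).
- Enabling feature: ring A (C3a, C4, C5, C6, C7, C7a) is a resorcinol with O1 on C7a and the hydroxyl on C6 meta to each other, H on C7 between them and the C3 side chain on C3a ortho to O1. This is the 2-alkyl-5-alkoxyphenol pattern that a vinylketene and an ynol ether assemble.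
- Forward: the C2–C3 chain is joined first (boron aldol of a 3,5-dimethoxyphenylacetyl imide with veratraldehyde) and lengthened to the E-diazo enone. Ring A is then built on the chain, C5 is iodinated, the dihydrofuran ring is closed, the styryl arm is attached and all ethers are cleaved.
- Stereochemistry: C3 (S) comes from the (R)-4-benzyloxazolidinone in the syn aldol and is carried through unchanged. C2 (S) is set in the ring closure, trans to the C3 aryl group. The E-alkene comes from the Heck reaction.

Key step: step 7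

Assumption: positions of the target are given in benzofuran numbering (O1, C2, C3, C3a, C4 to C7, C7a), and the arylacetyl imide is taken to follow the normal Z-enolate course of the boron aldol.

**Route**

Step 1
Reactants: 1 3,5-dimethoxyphenylacetic acid; 2 (R)-4-benzyl-1,3-oxazolidin-2-one
Product: 4 (R)-4-benzyl-3-[(3,5-dimethoxyphenyl)acetyl]-1,3-oxazolidin-2-one, via mixed pivalic anhydride 3 (not isolated)
Conditions: PivCl, Et3N, THF, −20 °C; then LiCl, 2, −20 °C → rt
Reagents that add atoms: none
Why: N-acylation of an oxazolidinone through the mixed pivalic anhydride with LiCl/Et3N activation is a standard one-pot method for arylacetic acids and avoids the ketene that an arylacetyl chloride would form with base.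

Step 2
Reactants: 4 (R)-4-benzyl-3-[(3,5-dimethoxyphenyl)acetyl]-1,3-oxazolidin-2-one; 5 veratraldehyde (3,4-dimethoxybenzaldehyde)
Product: 7 (R)-4-benzyl-3-[(2R,3R)-3-(3,4-dimethoxyphenyl)-2-(3,5-dimethoxyphenyl)-3-hydroxypropanoyl]-1,3-oxazolidin-2-one, via Z-dibutylboron enolate 6 (not isolated)
Conditions: Bu2BOTf, iPr2NEt, CH2Cl2, −78 → 0 °C; 5, −78 → 0 °C; then pH 7 buffer, MeOH, 30% H2O2, 0 °C
Reagents that add atoms: none
Why: This is an Evans syn aldol reaction in which the Z boron enolate adds to the aldehyde through a closed Zimmerman–Traxler chair on the enolate face away from the benzyl group of the (R)-auxiliary, so that C2 (the later C3 of the target, R here) and the carbinol carbon C3 (R) are set together as the syn pair.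

Step 3
Reactants: 7 syn aldol adduct
Product: 8 (R)-4-benzyl-3-[(2R,3R)-3-(tert-butyldimethylsilyloxy)-3-(3,4-dimethoxyphenyl)-2-(3,5-dimethoxyphenyl)propanoyl]-1,3-oxazolidin-2-one
Conditions: TBSOTf, 2,6-lutidine, CH2Cl2, −78 → 0 °C
Reagents that add atoms: tert-butyldimethylsilyl trifluoromethanesulfonate, CC(C)(C)[Si](C)(C)OS(=O)(=O)C(F)(F)F
Why: Silylation of a hindered secondary alcohol with the silyl triflate and a hindered pyridine base is routine, and it blocks retro-aldol cleavage in the steps that follow.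

Step 4
Reactants: 8 silylated imide
Product: 9 (2S,3R)-3-(tert-butyldimethylsilyloxy)-3-(3,4-dimethoxyphenyl)-2-(3,5-dimethoxyphenyl)propan-1-ol
Conditions: LiBH4, H2O (1 equiv), Et2O, 0 °C
Reagents that add atoms: none
Why: Reductive removal of the oxazolidinone with LiBH4 takes the exocyclic imide carbonyl to the primary alcohol and returns auxiliary 2, and the silyl ether and the α-aryl stereocentre should not be affected (the descriptor at C2 changes only because the priorities change).

Step 5
Reactants: 9 primary alcohol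
Product: 11 (3E,5R,6R)-6-(tert-butyldimethylsilyloxy)-6-(3,4-dimethoxyphenyl)-5-(3,5-dimethoxyphenyl)hex-3-en-2-one, via aldehyde 10 (not isolated)
Conditions: Dess–Martin periodinane, CH2Cl2, 0 °C → rt; then Ph3P=CHC(O)CH3 (3 equiv), rt
Reagents that add atoms: 1-(triphenylphosphoranylidene)propan-2-one, CC(=O)C=P(c1ccccc1)(c1ccccc1)c1ccccc1
Why: Dess–Martin oxidation followed in the same flask by Wittig olefination with the stabilised acetonyl ylide exposes the epimerisable α-aryl aldehyde to no base stronger than the ylide, and a stabilised ylide should give the E-enone.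

Step 6
Reactants: 11 methyl enone
Product: 13 (3E,5R,6R)-6-(tert-butyldimethylsilyloxy)-1-diazo-6-(3,4-dimethoxyphenyl)-5-(3,5-dimethoxyphenyl)hex-3-en-2-one, via trifluoroacetyl ketone 12 (not isolated)
Conditions: LiN(SiMe3)2, THF, −78 °C; CF3CO2CH2CF3, −78 °C; 5% aq HCl; then MsN3, Et3N, H2O (1 equiv), MeCN, rt
Reagents that add atoms: methanesulfonyl azide, CS(=O)(=O)N=[N+]=[N-]
Why: This is a detrifluoroacetylative diazo transfer, in which kinetic deprotonation of the methyl group at −78 °C and Claisen acylation give a 1,3-diketone that accepts the diazo group from the sulfonyl azide and loses the trifluoroacetyl group as the sulfonamide, a sequence established for methyl enones that do not undergo direct diazo transfer.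

Step 7
Reactants: 13 diazo enone; 14 ethoxyethyne
Product: 19 2-[(1S,2R)-2-(tert-butyldimethylsilyloxy)-2-(3,4-dimethoxyphenyl)-1-(3,5-dimethoxyphenyl)ethyl]-5-ethoxyphenol, via vinylketene 15 (not isolated), via cyclobutenone 16 (not isolated), via dienylketene 17 (not isolated), via cyclohexadienone 18 (not isolated)
Conditions: hν (medium-pressure Hg lamp, Pyrex filter), 14 (3 equiv), degassed ClCH2CH2Cl, 25 °C; then 80 °C
Reagents that add atoms: none
Why: Pyrex-filtered light, absorbed by the diazo enone and not by the aryl ethers, expels N2 from 13 and the alkenyl group migrates to the diazo carbon (Wolff rearrangement, C4–C5) to give vinylketene 15, whose carbonyl carbon (later C7a) bonds to the nucleophilic CH terminus of 14 (C7–C7a) and whose α-carbon bonds to the ethoxy-bearing carbon (C5–C6) in a [2+2] cycloaddition to cyclobutenone 16. Four-electron electrocyclic opening of 16, by light or in the 80 °C stage, gives dienylketene 17, which closes by 6π electrocyclisation (C3a–C7a) to dienone 18 and tautomerises to phenol 19. The closest known reaction type is the Danheiser benzannulation in its α-diazo ketone variant with alkoxyalkynes. Ring A is the only ring that lasts, and it closes as a six-membered carbocycle by thermal disrotatory 6π electrocyclisation of the ketene carbon onto the terminal alkene carbon, the four-membered ring of 16 being opened again. No lasting stereocentre is formed, since C4 of 16 and C6 of 18 vanish on aromatisation, and the two benzylic centres of the chain are spectators in a medium free of acid and base. The step needs one regiochemistry, which the polarity of the ketene (electrophilic carbonyl carbon) and of the ynol ether (nucleophilic β-carbon) secures so that OEt ends on C6, meta to the new hydroxyl with H7 between them and the chain on C3a ortho to the hydroxyl, and the E geometry of 13 keeps the chain on the outside in the 6π closure, while the excess of 14 limits capture of 15 by the phenol formed.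

Step 8
Reactants: 19 phenol
Product: 20 2-[(1S,2R)-2-(tert-butyldimethylsilyloxy)-2-(3,4-dimethoxyphenyl)-1-(3,5-dimethoxyphenyl)ethyl]-5-ethoxy-4-iodophenol
Conditions: NaI, NaOH, aq NaOCl (1 equiv, slow addition), MeOH–THF, 0 °C
Reagents that add atoms: sodium iodide, [Na+].[I-]
Why: Electrophilic aromatic iodination of a phenoxide by hypoiodite made in the flask touches only ring A, the sole free phenol, because the methoxylated rings are inert to this reagent in base, and it should go para to the phenoxide oxygen (C5 of the target) in preference to the position between the two oxygens (C7), the usual outcome of this reagent with phenols whose para position is free.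

Step 9
Reactants: 20 iodophenol
Product: 21 (2S,3S)-2-(3,4-dimethoxyphenyl)-3-(3,5-dimethoxyphenyl)-6-ethoxy-5-iodo-2,3-dihydro-1-benzofuran
Conditions: CF3CO2H, CH2Cl2, −20 → 0 °C
Reagents that add atoms: none
Why: Acid ionises the 3,4-dimethoxybenzylic silyl ether to a para-methoxy-stabilised benzylic cation that the neighbouring phenol oxygen captures in a five-membered ring closure (cyclodehydration of the SN1 type), and attack on the face away from the C3 aryl group, backed by the greater stability of the trans isomer if the closure is reversible, should set C2 as S and trans to the unchanged C3.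

Step 10
Reactants: 21 aryl iodide; 22 3,5-dimethoxystyrene
Product: 23 (2S,3S)-2-(3,4-dimethoxyphenyl)-3-(3,5-dimethoxyphenyl)-5-[(E)-2-(3,5-dimethoxyphenyl)ethenyl]-6-ethoxy-2,3-dihydro-1-benzofuran
Conditions: Pd(OAc)2 (5 mol %), P(o-tol)3, Et3N, DMF, 100 °C
Reagents that add atoms: none
Why: In this Mizoroki–Heck reaction, oxidative addition of the aryl iodide to zerovalent palladium formed in situ, syn insertion of the styrene at its terminal carbon and syn β-hydride elimination should give the E-stilbene.

Step 11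
Reactants: 23 heptaalkyl ether
Product: 24 (2S,3S)-2-(3,4-dihydroxyphenyl)-3-(3,5-dihydroxyphenyl)-5-[(E)-2-(3,5-dihydroxyphenyl)ethenyl]-2,3-dihydro-1-benzofuran-6-ol
Conditions: BBr3 (14 equiv), CH2Cl2, −78 °C → rt; then ice-water
Reagents that add atoms: none
Why: Lewis acid-mediated cleavage of aryl alkyl ethers by BBr3 removes the six methyl groups and the ethyl group as alkyl bromides, as is usual for methylated stilbenoids, and neither stereocentre nor the E-alkene takes part, since no nucleophilic ring lies within reach of the C5 styryl group and the trans dihydrofuran is the stable isomer.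

**Compound list**

1 | 3,5-dimethoxyphenylacetic acid | COc1cc(OC)cc(CC(=O)O)c1 | starting material
2 | (R)-4-benzyl-1,3-oxazolidin-2-one | O=C1N[C@H](Cc2ccccc2)CO1 | starting material
3 | (3,5-dimethoxyphenyl)acetic pivalic anhydride | COc1cc(OC)cc(CC(=O)OC(=O)C(C)(C)C)c1 | intermediate
4 | (R)-4-benzyl-3-[(3,5-dimethoxyphenyl)acetyl]-1,3-oxazolidin-2-one | COc1cc(OC)cc(CC(=O)N2[C@H](Cc3ccccc3)COC2=O)c1 | intermediate
5 | veratraldehyde (3,4-dimethoxybenzaldehyde) | COc1ccc(C=O)cc1OC | starting material
6 | Z-dibutylboron enolate of 4 | CCCCB(CCCC)O/C(=C\c1cc(OC)cc(OC)c1)N1[C@H](Cc2ccccc2)COC1=O | intermediate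
7 | (R)-4-benzyl-3-[(2R,3R)-3-(3,4-dimethoxyphenyl)-2-(3,5-dimethoxyphenyl)-3-hydroxypropanoyl]-1,3-oxazolidin-2-one | O[C@@H](c1ccc(OC)c(OC)c1)[C@H](C(=O)N1[C@H](Cc2ccccc2)COC1=O)c1cc(OC)cc(OC)c1 | intermediate
8 | (R)-4-benzyl-3-[(2R,3R)-3-(tert-butyldimethylsilyloxy)-3-(3,4-dimethoxyphenyl)-2-(3,5-dimethoxyphenyl)propanoyl]-1,3-oxazolidin-2-one | CC(C)(C)[Si](C)(C)O[C@@H](c1ccc(OC)c(OC)c1)[C@H](C(=O)N1[C@H](Cc2ccccc2)COC1=O)c1cc(OC)cc(OC)c1 | intermediate
9 | (2S,3R)-3-(tert-butyldimethylsilyloxy)-3-(3,4-dimethoxyphenyl)-2-(3,5-dimethoxyphenyl)propan-1-ol | CC(C)(C)[Si](C)(C)O[C@@H](c1ccc(OC)c(OC)c1)[C@H](CO)c1cc(OC)cc(OC)c1 | intermediate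
10 | (2R,3R)-3-(tert-butyldimethylsilyloxy)-3-(3,4-dimethoxyphenyl)-2-(3,5-dimethoxyphenyl)propanal | CC(C)(C)[Si](C)(C)O[C@@H](c1ccc(OC)c(OC)c1)[C@H](C=O)c1cc(OC)cc(OC)c1 | intermediate
11 | (3E,5R,6R)-6-(tert-butyldimethylsilyloxy)-6-(3,4-dimethoxyphenyl)-5-(3,5-dimethoxyphenyl)hex-3-en-2-one | CC(C)(C)[Si](C)(C)O[C@@H](c1ccc(OC)c(OC)c1)[C@H](/C=C/C(C)=O)c1cc(OC)cc(OC)c1 | intermediate
12 | (5E,7R,8R)-8-(tert-butyldimethylsilyloxy)-8-(3,4-dimethoxyphenyl)-7-(3,5-dimethoxyphenyl)-1,1,1-trifluorooct-5-ene-2,4-dione | CC(C)(C)[Si](C)(C)O[C@@H](c1ccc(OC)c(OC)c1)[C@H](/C=C/C(=O)CC(=O)C(F)(F)F)c1cc(OC)cc(OC)c1 | intermediate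
13 | (3E,5R,6R)-6-(tert-butyldimethylsilyloxy)-1-diazo-6-(3,4-dimethoxyphenyl)-5-(3,5-dimethoxyphenyl)hex-3-en-2-one | CC(C)(C)[Si](C)(C)O[C@@H](c1ccc(OC)c(OC)c1)[C@H](/C=C/C(=O)C=[N+]=[N-])c1cc(OC)cc(OC)c1 | intermediate
14 | ethoxyethyne | CCOC#C | starting material
15 | (3E,5R,6R)-6-(tert-butyldimethylsilyloxy)-6-(3,4-dimethoxyphenyl)-5-(3,5-dimethoxyphenyl)hexa-1,3-dien-1-one (vinylketene) | CC(C)(C)[Si](C)(C)O[C@@H](c1ccc(OC)c(OC)c1)[C@H](/C=C/C=C=O)c1cc(OC)cc(OC)c1 | intermediate
16 | 4-[(1E,3R,4R)-4-(tert-butyldimethylsilyloxy)-4-(3,4-dimethoxyphenyl)-3-(3,5-dimethoxyphenyl)but-1-enyl]-3-ethoxycyclobut-2-en-1-one (both epimers at ring C4) | CC(C)(C)[Si](C)(C)O[C@@H](c1ccc(OC)c(OC)c1)[C@H](/C=C/C1C(=O)C=C1OCC)c1cc(OC)cc(OC)c1 | intermediate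
17 | (3E,5E,7R,8R)-8-(tert-butyldimethylsilyloxy)-8-(3,4-dimethoxyphenyl)-7-(3,5-dimethoxyphenyl)-3-ethoxyocta-1,3,5-trien-1-one (dienylketene) | CC(C)(C)[Si](C)(C)O[C@@H](c1ccc(OC)c(OC)c1)[C@H](/C=C/C=C(OCC)\C=C=O)c1cc(OC)cc(OC)c1 | intermediate
18 | 6-[(1R,2R)-2-(tert-butyldimethylsilyloxy)-2-(3,4-dimethoxyphenyl)-1-(3,5-dimethoxyphenyl)ethyl]-3-ethoxycyclohexa-2,4-dien-1-one (both epimers at ring C6) | CC(C)(C)[Si](C)(C)O[C@@H](c1ccc(OC)c(OC)c1)[C@H](C1C=CC(OCC)=CC1=O)c1cc(OC)cc(OC)c1 | intermediate
19 | 2-[(1S,2R)-2-(tert-butyldimethylsilyloxy)-2-(3,4-dimethoxyphenyl)-1-(3,5-dimethoxyphenyl)ethyl]-5-ethoxyphenol | CC(C)(C)[Si](C)(C)O[C@@H](c1ccc(OC)c(OC)c1)[C@H](c1ccc(OCC)cc1O)c1cc(OC)cc(OC)c1 | intermediate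
20 | 2-[(1S,2R)-2-(tert-butyldimethylsilyloxy)-2-(3,4-dimethoxyphenyl)-1-(3,5-dimethoxyphenyl)ethyl]-5-ethoxy-4-iodophenol | CC(C)(C)[Si](C)(C)O[C@@H](c1ccc(OC)c(OC)c1)[C@H](c1cc(I)c(OCC)cc1O)c1cc(OC)cc(OC)c1 | intermediate
21 | (2S,3S)-2-(3,4-dimethoxyphenyl)-3-(3,5-dimethoxyphenyl)-6-ethoxy-5-iodo-2,3-dihydro-1-benzofuran | Ic1cc2c(cc1OCC)O[C@H](c1ccc(OC)c(OC)c1)[C@H]2c1cc(OC)cc(OC)c1 | intermediate
22 | 3,5-dimethoxystyrene | COc1cc(OC)cc(C=C)c1 | starting material
23 | (2S,3S)-2-(3,4-dimethoxyphenyl)-3-(3,5-dimethoxyphenyl)-5-[(E)-2-(3,5-dimethoxyphenyl)ethenyl]-6-ethoxy-2,3-dihydro-1-benzofuran | COc1cc(OC)cc(/C=C/c2cc3c(cc2OCC)O[C@H](c2ccc(OC)c(OC)c2)[C@H]3c2cc(OC)cc(OC)c2)c1 | intermediate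
24 | (2S,3S)-2-(3,4-dihydroxyphenyl)-3-(3,5-dihydroxyphenyl)-5-[(E)-2-(3,5-dihydroxyphenyl)ethenyl]-2,3-dihydro-1-benzofuran-6-ol | Oc1cc(O)cc(/C=C/c2cc3c(cc2O)O[C@H](c2ccc(O)c(O)c2)[C@H]3c2cc(O)cc(O)c2)c1 | target

**Count**

Total steps: 11. Longest linear sequence: 11 steps (1 → 24); 2, 5, 14 and 22 enter along the way.

**Steps most likely to fail**

Step 7. The Wolff rearrangement may stall because the dimethoxyaryl groups take up part of the light or the E-alkene isomerises, and the vinylketene may be lost to dimerisation or to acylation of the phenol already formed before the volatile ynol ether adds. The fallback makes the same vinylketene without light, by dehydrochlorination of an acid chloride. It sets out from 13: Wolff rearrangement promoted by PhCO2Ag and Et3N in aqueous THF (dark, rt) should give (3E,5R,6R)-6-(tert-butyldimethylsilyloxy)-6-(3,4-dimethoxyphenyl)-5-(3,5-dimethoxyphenyl)hex-3-enoic acid F1. Treatment with 1-chloro-N,N,2-trimethylprop-1-en-1-amine in CH2Cl2 converts it under neutral conditions into (3E,5R,6R)-6-(tert-butyldimethylsilyloxy)-6-(3,4-dimethoxyphenyl)-5-(3,5-dimethoxyphenyl)hex-3-enoyl chloride F2. Slow addition of Et3N to F2 and an excess of 14 in toluene at rt generates vinylketene 15 in the presence of the ketenophile. Warming to 80 °C takes cyclobutenone 16 on to 19, where the route is rejoined.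

Step 9. The benzylic cation may lose the C3 proton, or take up the C3 hydride, instead of being captured by oxygen. This gives a triarylethene and, if that alkene is protonated again, erodes the C3 configuration. The fallback closes the ring by displacement instead of ionisation. It sets out from 20: Bu4NF buffered with AcOH in THF should free 2-[(1S,2R)-2-(3,4-dimethoxyphenyl)-1-(3,5-dimethoxyphenyl)-2-hydroxyethyl]-5-ethoxy-4-iodophenol F3. Mitsunobu cyclisation (PPh3, diisopropyl azodicarboxylate, THF, 0 °C) then lets the phenoxide displace the activated benzylic oxygen with inversion. Because the diol is the syn isomer, inversion at C2 gives the trans compound 21 directly, where the route is rejoined.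

Step 5. The hindered α-aryl aldehyde may react slowly with the stabilised ylide, so that enolisation (epimerisation at the later C3) and β-elimination of the silanolate gain ground. The fallback uses a faster, lithium-activated phosphonate olefination that brings the diazo ketone with it. It sets out from 9: oxidation as before gives aldehyde 10, which is treated at once with diethyl (3-diazo-2-oxopropyl)phosphonate F4 (a known reagent, prepared from diethylphosphonoacetyl chloride and diazomethane) and LiCl/iPr2NEt in MeCN at 0 °C. This Horner–Wadsworth–Emmons reaction should give the E-diazo enone 13 directly, where the route is rejoined, and it also removes the strongly basic enolisation of step 6.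

**Further compounds**

F1 | step 7 | (3E,5R,6R)-6-(tert-butyldimethylsilyloxy)-6-(3,4-dimethoxyphenyl)-5-(3,5-dimethoxyphenyl)hex-3-enoic acid | CC(C)(C)[Si](C)(C)O[C@@H](c1ccc(OC)c(OC)c1)[C@H](/C=C/CC(=O)O)c1cc(OC)cc(OC)c1
F2 | step 7 | (3E,5R,6R)-6-(tert-butyldimethylsilyloxy)-6-(3,4-dimethoxyphenyl)-5-(3,5-dimethoxyphenyl)hex-3-enoyl chloride | CC(C)(C)[Si](C)(C)O[C@@H](c1ccc(OC)c(OC)c1)[C@H](/C=C/CC(=O)Cl)c1cc(OC)cc(OC)c1
F3 | step 9 | 2-[(1S,2R)-2-(3,4-dimethoxyphenyl)-1-(3,5-dimethoxyphenyl)-2-hydroxyethyl]-5-ethoxy-4-iodophenol | O[C@@H](c1ccc(OC)c(OC)c1)[C@H](c1cc(I)c(OCC)cc1O)c1cc(OC)cc(OC)c1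
F4 | step 5 | diethyl (3-diazo-2-oxopropyl)phosphonate | CCOP(=O)(CC(=O)C=[N+]=[N-])OCC
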